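**Plan**

1. Retrosynthesis: the pyranone ring (ring C of the flavone) is opened at O1–C2 and C4–C4a (carbonylative annulation of an ortho-iodophenol with CO and the ring B alkyne). The ArCH2–C1′ bond is cut next (benzylic Grignard reagent plus a vinylogous ester). Last, the cyclohexane ring is cut at C5′–C6′ (CH2–CMe2) and C2′–C3′ (C(OH)Me–CH2).
2. Enabling feature: in the 2-hydroxy-2,6,6-trimethylcyclohexyl ring, C6′ (CMe2) and C2′ (CMe) both sit on C1′. With C1′ and C3′ raised to carbonyls the ring is 2,4,4-trimethylcyclohexane-1,3-dione, in which C6′ and C2′ are the two α-carbons of an isopropyl ethyl ketone and C3′–C4′–C5′ is an acrylate.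
3. Forward order: the carbocycle is made first in one Michael–Claisen operation; the C1′ carbonyl takes up the arylmethyl group with carbonyl transposition; the C3′ carbonyl serves as stereochemical handle and is then removed; ring C and ring B are attached last.
4. Stereochemistry: a CBS reduction sets a temporary carbinol at C3′; syn hydroboration of the C1′=C2′ alkene anti to that oxygen sets C1′ and C2′ together (OH trans to the arylmethyl group); the C3′ oxygen is removed by radical deoxygenation.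

Key step: step 1

Remark: the sense of the CBS reduction in step 7 is assigned with the alkenyl carbon as the large group; if the opposite sense applied, the (R)-catalyst would be taken.

**Step 1**
Reactants: 1 2-methylpentan-3-one; 2 methyl prop-2-enoate
Product: 4 2,4,4-trimethylcyclohexane-1,3-dione, via keto ester 3 (not isolated)
Conditions: KOtBu (2.2 equiv), t-BuOH/THF, 0 °C, slow addition of 2, then 60 °C; aq. HCl
Reagents that add atoms: none
Why: Under equilibrating alkoxide conditions the isopropyl-side enolate of 1 adds to the β-carbon of 2 (Michael addition), which forms the quaternary carbon and gives keto ester 3, and the enolate at the ethyl CH2 of 3 then attacks the ester carbonyl in an intramolecular Claisen (Dieckmann-type) acylation with loss of methoxide. The closest known reaction type is the Michael–Claisen [3+3] annulation of isopropyl ketones with acrylates to 4,4-dimethylcyclohexane-1,3-diones. The six-membered ring closes in the 6-(enolendo)-exo-trig mode. The one new stereocenter (C2 of the dione) is an enolised 1,3-dicarbonyl carbon, needs no control and becomes sp2 in step 2. The step needs regioselectivity in the order of bond formation: the alternative order (Michael at the ethyl carbon, Claisen at the isopropyl carbon) gives a 2,2-disubstituted dione that cannot form a stabilised enolate and is reopened by retro-Claisen, whereas 4 is trapped as its potassium enolate; slow addition of 2 suppresses double Michael addition.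

**Step 2**
Reactants: 4 2,4,4-trimethylcyclohexane-1,3-dione
Product: 5 2,6,6-trimethyl-3-(2-methylpropoxy)cyclohex-2-en-1-one
Conditions: i-BuOH, TsOH·H2O (cat.), toluene, reflux, Dean–Stark; chromatography to remove the regioisomeric enol ether
Reagents that add atoms: 2-methylpropan-1-ol, CC(C)CO
Why: Acid-catalysed enol etherification should take place at the carbonyl remote from the gem-dimethyl carbon, which leaves the ketone next to CMe2 as the only carbonyl for the later 1,2-addition (vinylogous ester formation for a Stork–Danheiser sequence).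

**Step 3**
Reactants: 6 3,5-bis(benzyloxy)phenol
Product: 7 [3,5-bis(benzyloxy)phenoxy]tri(propan-2-yl)silane
Conditions: TIPSCl, imidazole, DMF, rt
Reagents that add atoms: chlorotri(propan-2-yl)silane, CC(C)[Si](Cl)(C(C)C)C(C)C
Why: Silylation of the phenol gives a bulky, base-stable, non-directing ether that marks this oxygen as the later pyranone oxygen.

**Step 4**
Reactants: 7 [3,5-bis(benzyloxy)phenoxy]tri(propan-2-yl)silane
Product: 9 [2,6-bis(benzyloxy)-4-{[tri(propan-2-yl)silyl]oxy}phenyl]methanol, via aryllithium 8 (not isolated)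
Conditions: n-BuLi, THF, 0 °C to rt; (CH2O)n, 0 °C to rt; H2O
Reagents that add atoms: formaldehyde (as paraformaldehyde), C=O
Why: Directed ortho-lithiation should occur at the position flanked by the two benzyloxy groups (the silyloxy group is a poor director and shields its own ortho positions), and the aryllithium is trapped by formaldehyde.

**Step 5**
Reactants: 9 [2,6-bis(benzyloxy)-4-{[tri(propan-2-yl)silyl]oxy}phenyl]methanol
Product: 10 [3,5-bis(benzyloxy)-4-(chloromethyl)phenoxy]tri(propan-2-yl)silane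
Conditions: PPh3, CCl4, CH2Cl2, 0 °C; used at once
Reagents that add atoms: tetrachloromethane, ClC(Cl)(Cl)Cl
Why: Appel chlorination converts the electron-rich benzylic alcohol into the chloride under neutral conditions that avoid ionisation.

**Step 6**
Reactants: 10 [3,5-bis(benzyloxy)-4-(chloromethyl)phenoxy]tri(propan-2-yl)silane; 5 2,6,6-trimethyl-3-(2-methylpropoxy)cyclohex-2-en-1-one
Product: 13 3-{[2,6-bis(benzyloxy)-4-{[tri(propan-2-yl)silyl]oxy}phenyl]methyl}-2,4,4-trimethylcyclohex-2-en-1-one, via Grignard reagent 11 (not isolated), via tertiary carbinol 12 (not isolated)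
Conditions: Mg (activated), THF, 0 °C; 5, 0 °C to rt; 1 M aq. HCl, THF, rt
Reagents that add atoms: water, O
Why: The benzylic Grignard reagent adds 1,2 to the hindered ketone of the vinylogous ester and acid then hydrolyses the enol ether with loss of water (Stork–Danheiser carbonyl transposition), which places the arylmethyl group on the carbon next to CMe2 and the carbonyl on the former ester carbon.

**Step 7**
Reactants: 13 3-{[2,6-bis(benzyloxy)-4-{[tri(propan-2-yl)silyl]oxy}phenyl]methyl}-2,4,4-trimethylcyclohex-2-en-1-one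
Product: 14 (1R)-3-{[2,6-bis(benzyloxy)-4-{[tri(propan-2-yl)silyl]oxy}phenyl]methyl}-2,4,4-trimethylcyclohex-2-en-1-ol
Conditions: (S)-2-methyl-CBS-oxazaborolidine (20 mol%), BH3·SMe2, THF, −20 °C; MeOH
Reagents that add atoms: none
Why: CBS reduction differentiates the alkenyl side (large) from the ring CH2 side (small) of the 2-substituted cyclohexenone and should give the (R)-allylic alcohol, the stereocenter from which both final stereocenters are relayed.

**Step 8**
Reactants: 14 (1R)-3-{[2,6-bis(benzyloxy)-4-{[tri(propan-2-yl)silyl]oxy}phenyl]methyl}-2,4,4-trimethylcyclohex-2-en-1-ol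
Product: 16 (1R,2R,3S)-3-{[2,6-bis(benzyloxy)-4-{[tri(propan-2-yl)silyl]oxy}phenyl]methyl}-2,4,4-trimethylcyclohexane-1,2-diol, via alkylborane 15 (not isolated)
Conditions: BH3·SMe2 (excess), THF, 0 to 40 °C; 30% H2O2, aq. NaOAc, 0 °C to rt
Reagents that add atoms: hydrogen peroxide, OO
Why: Hydroboration of the tetrasubstituted alkene should place boron on the carbon next to the carbinol (the other alkene carbon is neopentyl-like) and add H and B syn from the face anti to the allylic oxygen, so that oxidation with retention gives the tertiary alcohol trans to the arylmethyl group and sets C2 (R) and C3 (S) from the C1 (R) carbinol.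

**Step 9**
Reactants: 16 (1R,2R,3S)-3-{[2,6-bis(benzyloxy)-4-{[tri(propan-2-yl)silyl]oxy}phenyl]methyl}-2,4,4-trimethylcyclohexane-1,2-diol
Product: 17 O-[(1R,2R,3S)-3-{[2,6-bis(benzyloxy)-4-{[tri(propan-2-yl)silyl]oxy}phenyl]methyl}-2-hydroxy-2,4,4-trimethylcyclohexyl] O-phenyl carbonothioate
Conditions: PhOC(S)Cl, pyridine, DMAP (cat.), CH2Cl2, 0 °C to rt
Reagents that add atoms: O-phenyl carbonochloridothioate, S=C(Cl)Oc1ccccc1
Why: The secondary hydroxyl is acylated selectively (the tertiary hydroxyl is unreactive) to give the Barton–McCombie precursor.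

**Step 10**
Reactants: 17 O-[(1R,2R,3S)-3-{[2,6-bis(benzyloxy)-4-{[tri(propan-2-yl)silyl]oxy}phenyl]methyl}-2-hydroxy-2,4,4-trimethylcyclohexyl] O-phenyl carbonothioate
Product: 18 (1S,2S)-2-{[2,6-bis(benzyloxy)-4-{[tri(propan-2-yl)silyl]oxy}phenyl]methyl}-1,3,3-trimethylcyclohexan-1-ol
Conditions: Bu3SnH, AIBN (cat.), toluene, 90 °C
Reagents that add atoms: none
Why: Barton–McCombie deoxygenation removes the temporary secondary oxygen through a secondary radical that is reduced by the stannane, leaving the tertiary alcohol and both stereocenters untouched.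

**Step 11**
Reactants: 18 (1S,2S)-2-{[2,6-bis(benzyloxy)-4-{[tri(propan-2-yl)silyl]oxy}phenyl]methyl}-1,3,3-trimethylcyclohexan-1-ol
Product: 20 3,5-bis(benzyloxy)-4-{[(1S,2S)-2-hydroxy-2,6,6-trimethylcyclohexyl]methyl}-2-iodophenol, via phenol 19 (not isolated)
Conditions: TBAF, THF, 0 °C; NIS (1.0 equiv), −20 °C; aq. Na2S2O3, dilute aq. HCl
Reagents that add atoms: N-iodosuccinimide, O=C1CCC(=O)N1I
Why: Fluoride cleaves the aryl silyl ether and the liberated phenoxide is iodinated by NIS at an ortho position (the two are equivalent and the para position is blocked).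

**Step 12**
Reactants: 21 3,4-bis(benzyloxy)benzaldehyde
Product: 22 1,2-bis(benzyloxy)-4-ethynylbenzene
Conditions: dimethyl (1-diazo-2-oxopropyl)phosphonate, K2CO3, MeOH, rt
Reagents that add atoms: dimethyl (1-diazo-2-oxopropyl)phosphonate, CC(=O)C(=[N+]=[N-])P(=O)(OC)OC
Why: Ohira–Bestmann homologation converts the aldehyde into the terminal alkyne under mild base.

**Step 13**
Reactants: 20 3,5-bis(benzyloxy)-4-{[(1S,2S)-2-hydroxy-2,6,6-trimethylcyclohexyl]methyl}-2-iodophenol; 22 1,2-bis(benzyloxy)-4-ethynylbenzene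
Product: 24 5,7-bis(benzyloxy)-2-[3,4-bis(benzyloxy)phenyl]-6-{[(1S,2S)-2-hydroxy-2,6,6-trimethylcyclohexyl]methyl}-4H-chromen-4-one, via ynone 23 (not isolated)
Conditions: PdCl2(PPh3)2 (5 mol%), 1,3-bis(diphenylphosphino)propane (5 mol%), CO (1 atm), Et2NH, DMF, 60 °C
Reagents that add atoms: carbon monoxide, [C-]#[O+]
Why: Palladium-catalysed carbonylative Sonogashira coupling gives the ortho-hydroxyaryl ynone, which should cyclise 6-endo under the amine conditions to the flavone; only the free phenol oxygen can close the ring, so the alkyl group ends at C6.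

**Step 14**
Reactants: 24 5,7-bis(benzyloxy)-2-[3,4-bis(benzyloxy)phenyl]-6-{[(1S,2S)-2-hydroxy-2,6,6-trimethylcyclohexyl]methyl}-4H-chromen-4-one
Product: 25 2-(3,4-dihydroxyphenyl)-5,7-dihydroxy-6-{[(1S,2S)-2-hydroxy-2,6,6-trimethylcyclohexyl]methyl}-4H-chromen-4-one
Conditions: H2 (1 atm), Pd/C (10 wt% palladium on carbon), EtOAc/MeOH, rt
Reagents that add atoms: none
Why: Hydrogenolysis of the four benzyl ethers at ambient pressure frees the phenols without acid, so the tertiary alcohol and the flavone double bond should remain intact.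

**Compound list**

1 | 2-methylpentan-3-one | CCC(=O)C(C)C | starting material
2 | methyl prop-2-enoate | C=CC(=O)OC | starting material
3 | methyl 4,4-dimethyl-5-oxoheptanoate | CCC(=O)C(C)(C)CCC(=O)OC | intermediate
4 | 2,4,4-trimethylcyclohexane-1,3-dione | O=C1CCC(C)(C)C(=O)C1C | intermediate
5 | 2,6,6-trimethyl-3-(2-methylpropoxy)cyclohex-2-en-1-one | O=C1C(C)=C(OCC(C)C)CCC1(C)C | intermediate
6 | 3,5-bis(benzyloxy)phenol | Oc1cc(OCc2ccccc2)cc(OCc2ccccc2)c1 | starting material
7 | [3,5-bis(benzyloxy)phenoxy]tri(propan-2-yl)silane | CC(C)[Si](Oc1cc(OCc2ccccc2)cc(OCc2ccccc2)c1)(C(C)C)C(C)C | intermediate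
8 | [2,6-bis(benzyloxy)-4-{[tri(propan-2-yl)silyl]oxy}phenyl]lithium | [Li]c1c(OCc2ccccc2)cc(O[Si](C(C)C)(C(C)C)C(C)C)cc1OCc1ccccc1 | intermediate
9 | [2,6-bis(benzyloxy)-4-{[tri(propan-2-yl)silyl]oxy}phenyl]methanol | OCc1c(OCc2ccccc2)cc(O[Si](C(C)C)(C(C)C)C(C)C)cc1OCc1ccccc1 | intermediate
10 | [3,5-bis(benzyloxy)-4-(chloromethyl)phenoxy]tri(propan-2-yl)silane | ClCc1c(OCc2ccccc2)cc(O[Si](C(C)C)(C(C)C)C(C)C)cc1OCc1ccccc1 | intermediate
11 | {[2,6-bis(benzyloxy)-4-{[tri(propan-2-yl)silyl]oxy}phenyl]methyl}magnesium chloride | Cl[Mg]Cc1c(OCc2ccccc2)cc(O[Si](C(C)C)(C(C)C)C(C)C)cc1OCc1ccccc1 | intermediate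
12 | 1-{[2,6-bis(benzyloxy)-4-{[tri(propan-2-yl)silyl]oxy}phenyl]methyl}-2,6,6-trimethyl-3-(2-methylpropoxy)cyclohex-2-en-1-ol (racemic) | CC(C)COC1=C(C)C(O)(Cc2c(OCc3ccccc3)cc(O[Si](C(C)C)(C(C)C)C(C)C)cc2OCc2ccccc2)C(C)(C)CC1 | intermediate
13 | 3-{[2,6-bis(benzyloxy)-4-{[tri(propan-2-yl)silyl]oxy}phenyl]methyl}-2,4,4-trimethylcyclohex-2-en-1-one | CC1=C(Cc2c(OCc3ccccc3)cc(O[Si](C(C)C)(C(C)C)C(C)C)cc2OCc2ccccc2)C(C)(C)CCC1=O | intermediate
14 | (1R)-3-{[2,6-bis(benzyloxy)-4-{[tri(propan-2-yl)silyl]oxy}phenyl]methyl}-2,4,4-trimethylcyclohex-2-en-1-ol | O[C@@H]1CCC(C)(C)C(Cc2c(OCc3ccccc3)cc(O[Si](C(C)C)(C(C)C)C(C)C)cc2OCc2ccccc2)=C1C | intermediate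
15 | alkylborane from 14 (boron on C2, oxygen at C1 borylated) | CC1(C)CC[C@@H](OB)[C@](C)(B)[C@H]1Cc1c(OCc2ccccc2)cc(O[Si](C(C)C)(C(C)C)C(C)C)cc1OCc1ccccc1 | intermediate
16 | (1R,2R,3S)-3-{[2,6-bis(benzyloxy)-4-{[tri(propan-2-yl)silyl]oxy}phenyl]methyl}-2,4,4-trimethylcyclohexane-1,2-diol | CC1(C)CC[C@@H](O)[C@](C)(O)[C@H]1Cc1c(OCc2ccccc2)cc(O[Si](C(C)C)(C(C)C)C(C)C)cc1OCc1ccccc1 | intermediate
17 | O-[(1R,2R,3S)-3-{[2,6-bis(benzyloxy)-4-{[tri(propan-2-yl)silyl]oxy}phenyl]methyl}-2-hydroxy-2,4,4-trimethylcyclohexyl] O-phenyl carbonothioate | CC1(C)CC[C@@H](OC(=S)Oc2ccccc2)[C@](C)(O)[C@H]1Cc1c(OCc2ccccc2)cc(O[Si](C(C)C)(C(C)C)C(C)C)cc1OCc1ccccc1 | intermediate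
18 | (1S,2S)-2-{[2,6-bis(benzyloxy)-4-{[tri(propan-2-yl)silyl]oxy}phenyl]methyl}-1,3,3-trimethylcyclohexan-1-ol | CC1(C)CCC[C@](C)(O)[C@H]1Cc1c(OCc2ccccc2)cc(O[Si](C(C)C)(C(C)C)C(C)C)cc1OCc1ccccc1 | intermediate
19 | 3,5-bis(benzyloxy)-4-{[(1S,2S)-2-hydroxy-2,6,6-trimethylcyclohexyl]methyl}phenol | CC1(C)CCC[C@](C)(O)[C@H]1Cc1c(OCc2ccccc2)cc(O)cc1OCc1ccccc1 | intermediate
20 | 3,5-bis(benzyloxy)-4-{[(1S,2S)-2-hydroxy-2,6,6-trimethylcyclohexyl]methyl}-2-iodophenol | CC1(C)CCC[C@](C)(O)[C@H]1Cc1c(OCc2ccccc2)cc(O)c(I)c1OCc1ccccc1 | intermediate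
21 | 3,4-bis(benzyloxy)benzaldehyde | O=Cc1ccc(OCc2ccccc2)c(OCc2ccccc2)c1 | starting material
22 | 1,2-bis(benzyloxy)-4-ethynylbenzene | C#Cc1ccc(OCc2ccccc2)c(OCc2ccccc2)c1 | intermediate
23 | 1-[2,4-bis(benzyloxy)-6-hydroxy-3-{[(1S,2S)-2-hydroxy-2,6,6-trimethylcyclohexyl]methyl}phenyl]-3-[3,4-bis(benzyloxy)phenyl]prop-2-yn-1-one | CC1(C)CCC[C@](C)(O)[C@H]1Cc1c(OCc2ccccc2)cc(O)c(C(=O)C#Cc2ccc(OCc3ccccc3)c(OCc3ccccc3)c2)c1OCc1ccccc1 | intermediate
24 | 5,7-bis(benzyloxy)-2-[3,4-bis(benzyloxy)phenyl]-6-{[(1S,2S)-2-hydroxy-2,6,6-trimethylcyclohexyl]methyl}-4H-chromen-4-one | CC1(C)CCC[C@](C)(O)[C@H]1Cc1c(OCc2ccccc2)cc2oc(-c3ccc(OCc4ccccc4)c(OCc4ccccc4)c3)cc(=O)c2c1OCc1ccccc1 | intermediate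
25 | 2-(3,4-dihydroxyphenyl)-5,7-dihydroxy-6-{[(1S,2S)-2-hydroxy-2,6,6-trimethylcyclohexyl]methyl}-4H-chromen-4-one | CC1(C)CCC[C@](C)(O)[C@H]1Cc1c(O)cc2oc(-c3ccc(O)c(O)c3)cc(=O)c2c1O | target

**Step count and risks**

Total: 14 steps. Longest linear sequence: 11 steps (from 6 through steps 3 to 11, 13 and 14).

Steps most likely to fail:

1. Step 6. Formation of the electron-rich, doubly ortho-substituted benzylic Grignard reagent may be undermined by Wurtz homocoupling and ionisation of the chloride, and its addition to the hindered vinylogous ester may be slow. Fallback, setting out from 5 and 7 and returning at 13: MeLi is added to 5 and acid hydrolysis gives 2,3,4,4-tetramethylcyclohex-2-en-1-one F1. SeO2 in dioxane oxidises the γ-methyl group to 2,6,6-trimethyl-3-oxocyclohex-1-ene-1-carbaldehyde F2. Aryllithium 8 (from 7 and n-BuLi as in step 4) adds to the aldehyde to give the carbinol 3-{[2,6-bis(benzyloxy)-4-{[tri(propan-2-yl)silyl]oxy}phenyl](hydroxy)methyl}-2,4,4-trimethylcyclohex-2-en-1-one F3. Ionic hydrogenation (Et3SiH, CF3CO2H, CH2Cl2, −20 °C) removes the benzylic hydroxyl to give 13.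

2. Step 8. Hydroboration of the hindered tetrasubstituted alkene may be slow, and boron–oxygen β-elimination or attack from the wrong face would erode the stereochemical relay. Fallback, setting out from 14 and returning at 18: Myers allylic transposition (2-nitrobenzenesulfonylhydrazide, PPh3, diethyl azodicarboxylate, N-methylmorpholine, −30 °C to rt) gives by Mitsunobu inversion N-[(1S)-3-{[2,6-bis(benzyloxy)-4-{[tri(propan-2-yl)silyl]oxy}phenyl]methyl}-2,4,4-trimethylcyclohex-2-en-1-yl]-2-nitrobenzenesulfonohydrazide F4. On warming F4 loses the sulfinic acid and dinitrogen with suprafacial hydrogen delivery to the ring carbon and gives {3,5-bis(benzyloxy)-4-{[(1S)-2,6,6-trimethylcyclohex-2-en-1-yl]methyl}phenoxy}tri(propan-2-yl)silane F5. Mukaiyama hydration (Co(acac)2, PhSiH3, O2, i-PrOH, then PPh3) gives 18; here oxygen is expected to arrive equatorially, anti to the axial methyl of the gem-dimethyl carbon, but this facial preference is less secure than the syn addition of the main route.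

3. Step 13. Competing 5-exo closure to the aurone, or sluggish oxidative addition at the hindered, electron-rich aryl iodide, may divert the carbonylative annulation. Fallback, setting out from 20 and 21 and returning at 24: Stille coupling of 20 with tributyl(1-ethoxyethenyl)stannane (PdCl2(PPh3)2, toluene, 90 °C) gives 3,5-bis(benzyloxy)-2-(1-ethoxyethenyl)-4-{[(1S,2S)-2-hydroxy-2,6,6-trimethylcyclohexyl]methyl}phenol F6. Brief cold dilute aqueous HCl hydrolyses it to 1-[2,4-bis(benzyloxy)-6-hydroxy-3-{[(1S,2S)-2-hydroxy-2,6,6-trimethylcyclohexyl]methyl}phenyl]ethan-1-one F7. Claisen–Schmidt condensation with aldehyde 21 (KOH, EtOH) gives (2E)-1-[2,4-bis(benzyloxy)-6-hydroxy-3-{[(1S,2S)-2-hydroxy-2,6,6-trimethylcyclohexyl]methyl}phenyl]-3-[3,4-bis(benzyloxy)phenyl]prop-2-en-1-one F8. Oxidative cyclisation with catalytic I2 in DMSO at 110 °C gives 24.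

**Further compounds**

F1 | step 6 | 2,3,4,4-tetramethylcyclohex-2-en-1-one | CC1=C(C)C(C)(C)CCC1=O
F2 | step 6 | 2,6,6-trimethyl-3-oxocyclohex-1-ene-1-carbaldehyde | O=CC1=C(C)C(=O)CCC1(C)C
F3 | step 6 | 3-{[2,6-bis(benzyloxy)-4-{[tri(propan-2-yl)silyl]oxy}phenyl](hydroxy)methyl}-2,4,4-trimethylcyclohex-2-en-1-one | CC1=C(C(O)c2c(OCc3ccccc3)cc(O[Si](C(C)C)(C(C)C)C(C)C)cc2OCc2ccccc2)C(C)(C)CCC1=O
F4 | step 8 | N-[(1S)-3-{[2,6-bis(benzyloxy)-4-{[tri(propan-2-yl)silyl]oxy}phenyl]methyl}-2,4,4-trimethylcyclohex-2-en-1-yl]-2-nitrobenzenesulfonohydrazide | CC1(C)CC[C@H](N(N)S(=O)(=O)c2ccccc2[N+](=O)[O-])C(C)=C1Cc1c(OCc2ccccc2)cc(O[Si](C(C)C)(C(C)C)C(C)C)cc1OCc1ccccc1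
F5 | step 8 | {3,5-bis(benzyloxy)-4-{[(1S)-2,6,6-trimethylcyclohex-2-en-1-yl]methyl}phenoxy}tri(propan-2-yl)silane | CC1(C)CCC=C(C)[C@H]1Cc1c(OCc2ccccc2)cc(O[Si](C(C)C)(C(C)C)C(C)C)cc1OCc1ccccc1
F6 | step 13 | 3,5-bis(benzyloxy)-2-(1-ethoxyethenyl)-4-{[(1S,2S)-2-hydroxy-2,6,6-trimethylcyclohexyl]methyl}phenol | CC1(C)CCC[C@](C)(O)[C@H]1Cc1c(OCc2ccccc2)cc(O)c(C(=C)OCC)c1OCc1ccccc1
F7 | step 13 | 1-[2,4-bis(benzyloxy)-6-hydroxy-3-{[(1S,2S)-2-hydroxy-2,6,6-trimethylcyclohexyl]methyl}phenyl]ethan-1-one | CC1(C)CCC[C@](C)(O)[C@H]1Cc1c(OCc2ccccc2)cc(O)c(C(C)=O)c1OCc1ccccc1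
F8 | step 13 | (2E)-1-[2,4-bis(benzyloxy)-6-hydroxy-3-{[(1S,2S)-2-hydroxy-2,6,6-trimethylcyclohexyl]methyl}phenyl]-3-[3,4-bis(benzyloxy)phenyl]prop-2-en-1-one | CC1(C)CCC[C@](C)(O)[C@H]1Cc1c(OCc2ccccc2)cc(O)c(C(=O)/C=C/c2ccc(OCc3ccccc3)c(OCc3ccccc3)c2)c1OCc1ccccc1
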